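**Plan**

- Retrosynthesis: the exocyclic C3–CH2CO2H bond is cut first (ring cation plus acetate nucleophile). The three ring bonds C4–C5, C6–O1 and O2–C3 are then cut together, and last the side-chain bond C3'–C4' between two primary carbons.
- Enabling feature: in the 1,2-dioxane ring (O1, O2, C3, C4, C5, C6), C3–C4 with the C4 methyl is a propanal unit, C5–C6 with the C6 methyl and the side chain is a 2-methyl-1-alkene, and O1–O2 is a molecule of dioxygen.
- Forward: the phenyl-terminated half (from (S)-citronellyl bromide) and the methallyl half (by auxiliary alkylation) are joined by a copper-catalysed sp3–sp3 coupling. The only ring then forms in one aerobic three-component annulation as its C3 lactol; methanolysis, substitution at C3 and saponification finish the route.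
- Stereochemistry: C6' comes from the chiral pool, C2' from the oxazolidinone auxiliary, C4 from the amine catalyst, and C3 from axial attack on the ring cation. C6 is not controlled; its epimer is removed at the methyl ester.

Key step: step 8

Remark: ring atoms are numbered O1, O2, C3–C6 and side-chain carbons C1'–C10'; 18–20, 22 and crude 23 are expected together with their 6S epimers (19 and 20 also as anomers), only the 6R series is numbered, and the 6S ester is removed from 23 by preparative HPLC.

**Route**

Step 1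
Reactants: 1 (S)-citronellyl bromide
Product: 3 (4S)-6-bromo-4-methylhexanal, via secondary ozonide 2 (not isolated)
Conditions: O3, CH2Cl2, −78 °C; then Me2S, −78 °C → rt
Reagents that add atoms: ozone, [O-][O+]=O
Why: Ozonolysis with reductive work-up cleaves the electron-rich trisubstituted alkene to the aldehyde under neutral conditions that leave the primary bromide and the stereocentre (γ to the new carbonyl) untouched.

Step 2
Reactants: 3 (4S)-6-bromo-4-methylhexanal; 4 benzyltriphenylphosphonium bromide
Product: 6 [(5S)-7-bromo-5-methylhept-1-en-1-yl]benzene, via benzylidenetriphenylphosphorane 5 (not isolated)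
Conditions: 4, NaHMDS, THF, 0 °C; then 3, −78 °C → rt
Reagents that add atoms: none
Why: Wittig olefination of the aldehyde by the semi-stabilised ylide at low temperature should be much faster than alkylation of the ylide by the primary bromide, and the E/Z mixture is of no consequence because step 3 saturates it.

Step 3
Reactants: 6 [(5S)-7-bromo-5-methylhept-1-en-1-yl]benzene
Product: 7 [(5S)-7-bromo-5-methylheptyl]benzene
Conditions: H2 (1 atm), 5% Pt/C, EtOAc, rt
Reagents that add atoms: none
Why: Heterogeneous catalytic hydrogenation over platinum saturates the styrenyl alkene, while an unactivated primary C–Br bond and the arene should resist reduction under neutral conditions at 1 atm.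

Step 4
Reactants: 8 (4R)-4-benzyl-3-propanoyl-1,3-oxazolidin-2-one; 9 3-bromo-2-methylprop-1-ene
Product: 11 (4R)-4-benzyl-3-[(2S)-2,4-dimethylpent-4-enoyl]-1,3-oxazolidin-2-one, via sodium Z-enolate 10 (not isolated)
Conditions: NaHMDS, THF, −78 °C; then 9, −78 → −40 °C
Reagents that add atoms: none
Why: Evans asymmetric alkylation: the chelated Z-enolate is attacked by the allylic bromide on the face opposite the benzyl group of the (R)-auxiliary, which sets the (S) centre that becomes C2' of the side chain.

Step 5
Reactants: 11 (4R)-4-benzyl-3-[(2S)-2,4-dimethylpent-4-enoyl]-1,3-oxazolidin-2-one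
Product: 12 (2S)-2,4-dimethylpent-4-en-1-ol
Conditions: LiBH4, H2O (1 equiv), Et2O, 0 °C; aq. NaOH work-up
Reagents that add atoms: none
Why: Reductive cleavage of the N-acyl oxazolidinone with lithium borohydride attacks the exocyclic carbonyl and gives the primary alcohol without touching the α-stereocentre or the alkene, the auxiliary being recovered.

Step 6
Reactants: 12 (2S)-2,4-dimethylpent-4-en-1-ol
Product: 13 (2S)-2,4-dimethylpent-4-en-1-yl 4-methylbenzenesulfonate
Conditions: TsCl, Et3N, DMAP (cat.), CH2Cl2, 0 °C → rt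
Reagents that add atoms: 4-methylbenzenesulfonyl chloride, Cc1ccc(cc1)S(Cl)(=O)=O
Why: Sulfonylation of the primary alcohol gives a non-volatile primary electrophile for the coupling and does not involve the stereocentre.

Step 7
Reactants: 7 [(5S)-7-bromo-5-methylheptyl]benzene; 13 (2S)-2,4-dimethylpent-4-en-1-yl 4-methylbenzenesulfonate
Product: 15 (4R,8S)-2,4,8-trimethyl-12-phenyldodec-1-ene, via Grignard reagent 14 (not isolated)
Conditions: 7, Mg (I2 cat.), THF, 40 °C; then 13, Li2CuCl4 (5 mol %), THF, −20 °C → rt
Reagents that add atoms: none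
Why: Copper-catalysed cross-coupling of a primary Grignard reagent with a primary tosylate (Kochi-type, Li2CuCl4) joins C3' and C4' by substitution at carbons that are not stereogenic, so both methyl-bearing centres and the 1,1-disubstituted alkene pass through unchanged.

Step 8
Reactants: 15 (4R,8S)-2,4,8-trimethyl-12-phenyldodec-1-ene; 16 propanal; 17 dioxygen
Product: 19 (4S,6R)-4,6-dimethyl-6-[(2R,6S)-2,6-dimethyl-10-phenyldecyl]-1,2-dioxan-3-ol, via hydroperoxy aldehyde 18 (not isolated)
Conditions: (2R,5R)-5-benzyl-2-tert-butyl-3-methylimidazolidin-4-one·TFA (20 mol %), Mn(OAc)3·2H2O (10 mol %), Mn(OAc)2·4H2O (10 mol %), H2O (2 equiv), acetone/AcOH 4:1, 15 at 0.5 M, slow stream of dry air, 0 °C; 16 (5 equiv) added over several hours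
Reagents that add atoms: none
Why: Proposed new method: the imidazolidinone and 16 form an E-enamine that Mn(III) oxidises to a radical cation; its α-carbon (ring C4) adds to the CH2 terminus of 15 (C4–C5), the tertiary C6 radical is trapped by triplet O2 (C6–O1), Mn(II) reduces the peroxyl radical and thereby regenerates Mn(III), and after iminium hydrolysis hydroperoxy aldehyde 18 closes the O2–C3 bond by 6-exo-trig hemiacetalisation, so the ring forms redox-neutrally from the three components. The closest known reactions are the Mn(III)/O2 annulation of 1,3-dicarbonyl compounds with 1,1-disubstituted alkenes to 1,2-dioxan-3-ols and the enantioselective α-alkylation of aldehydes with simple alkenes through enamine radical cations, in which the adduct radical is quenched by hydrogen-atom transfer instead of O2. C4 is set (S) by the catalyst: in the (2R,5R) enantiomer the benzyl group covers the Si face of the enamine α-carbon, so the alkene bonds to the Re face. C6 arises from an acyclic tertiary radical without control, so the 6S epimer is expected in about equal amount and is carried along to ester 23, and C3 is an anomeric mixture that step 10 erases. The step needs attack at the unsubstituted alkene carbon, which the 1,1-disubstitution secures through the tertiary radical, and capture of the radical cation by the alkene ahead of O2, which the high alkene concentration, slow addition of excess 16 and the low oxygen pressure of air are meant to secure. Free propanal is not oxidised by Mn(III) at 0 °C, so a racemic path through a manganese enolate should stay negligible, and Mn(II) should intercept peroxyl radicals before they start autoxidation of the aldehyde.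

Step 9
Reactants: 19 (4S,6R)-4,6-dimethyl-6-[(2R,6S)-2,6-dimethyl-10-phenyldecyl]-1,2-dioxan-3-ol
Product: 20 (4S,6R)-3-methoxy-4,6-dimethyl-6-[(2R,6S)-2,6-dimethyl-10-phenyldecyl]-1,2-dioxane
Conditions: PPTS (cat.), MeOH, rt
Reagents that add atoms: methanol, CO
Why: Acid-catalysed acetalisation of the cyclic peroxyhemiacetal in excess methanol exchanges OH for OMe, and the mild acid should keep the small amount of ring-opened aldehyde from enolising at C4.

Step 10
Reactants: 20 (4S,6R)-3-methoxy-4,6-dimethyl-6-[(2R,6S)-2,6-dimethyl-10-phenyldecyl]-1,2-dioxane; 21 tert-butyl[(1-methoxyethenyl)oxy]dimethylsilane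
Product: 23 methyl 2-[(3S,4S,6R)-4,6-dimethyl-6-[(2R,6S)-2,6-dimethyl-10-phenyldecyl]-1,2-dioxan-3-yl]acetate, via peroxycarbenium triflate 22 (not isolated)
Conditions: TMSOTf (0.2 equiv), CH2Cl2, −78 °C; then preparative HPLC
Reagents that add atoms: none
Why: Lewis-acid ionisation of the 3-methoxy-1,2-dioxane and capture of the peroxycarbenium ion by the ketene silyl acetal (a Mukaiyama-type substitution known for 3-alkoxy-1,2-dioxanes) should proceed by axial attack on the half-chair that keeps the C4 methyl and the C6 side chain pseudo-equatorial, which places the arm cis to the C4 methyl, i.e. (3S), after which the 6S ester is removed by HPLC.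

Step 11
Reactants: 23 methyl 2-[(3S,4S,6R)-4,6-dimethyl-6-[(2R,6S)-2,6-dimethyl-10-phenyldecyl]-1,2-dioxan-3-yl]acetate
Product: 25 2-[(3S,4S,6R)-4,6-dimethyl-6-[(2R,6S)-2,6-dimethyl-10-phenyldecyl]-1,2-dioxan-3-yl]acetic acid, via lithium carboxylate 24 (not isolated)
Conditions: LiOH, THF/MeOH/H2O, 0 °C; then 1 M HCl to pH 3
Reagents that add atoms: lithium hydroxide, [Li+].[OH-]
Why: Saponification of the methyl ester with lithium hydroxide at 0 °C, a standard operation on 1,2-dioxane-3-acetates, followed by mild acidification should give the acid without touching the peroxide bond or any stereocentre.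

**Compound list**

1 | (S)-citronellyl bromide, (6S)-8-bromo-2,6-dimethyloct-2-ene | C[C@@H](CCC=C(C)C)CCBr | starting material
2 | 3-[(3S)-5-bromo-3-methylpentyl]-5,5-dimethyl-1,2,4-trioxolane (secondary ozonide, both epimers at the ring carbon) | C[C@@H](CCC1OOC(C)(C)O1)CCBr | intermediate
3 | (4S)-6-bromo-4-methylhexanal | C[C@@H](CCC=O)CCBr | intermediate
4 | benzyltriphenylphosphonium bromide | [Br-].C(c1ccccc1)[P+](c1ccccc1)(c1ccccc1)c1ccccc1 | starting material
5 | benzylidenetriphenylphosphorane | C(=P(c1ccccc1)(c1ccccc1)c1ccccc1)c1ccccc1 | intermediate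
6 | [(5S)-7-bromo-5-methylhept-1-en-1-yl]benzene (E/Z mixture) | C[C@@H](CCC=Cc1ccccc1)CCBr | intermediate
7 | [(5S)-7-bromo-5-methylheptyl]benzene | C[C@@H](CCCCc1ccccc1)CCBr | intermediate
8 | (4R)-4-benzyl-3-propanoyl-1,3-oxazolidin-2-one | CCC(=O)N1[C@H](Cc2ccccc2)COC1=O | starting material
9 | 3-bromo-2-methylprop-1-ene | CC(=C)CBr | starting material
10 | sodium (Z)-enolate of 8 | C/C=C(\[O-])N1[C@H](Cc2ccccc2)COC1=O.[Na+] | intermediate
11 | (4R)-4-benzyl-3-[(2S)-2,4-dimethylpent-4-enoyl]-1,3-oxazolidin-2-one | O=C([C@@H](C)CC(C)=C)N1[C@H](Cc2ccccc2)COC1=O | intermediate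
12 | (2S)-2,4-dimethylpent-4-en-1-ol | OC[C@@H](C)CC(C)=C | intermediate
13 | (2S)-2,4-dimethylpent-4-en-1-yl 4-methylbenzenesulfonate | Cc1ccc(cc1)S(=O)(=O)OC[C@@H](C)CC(C)=C | intermediate
14 | [(3S)-3-methyl-7-phenylheptyl]magnesium bromide | C[C@@H](CCCCc1ccccc1)CC[Mg]Br | intermediate
15 | (4R,8S)-2,4,8-trimethyl-12-phenyldodec-1-ene | C[C@@H](CCCCc1ccccc1)CCC[C@@H](C)CC(C)=C | intermediate
16 | propanal | CCC=O | starting material
17 | dioxygen | O=O | starting material
18 | (2S,4R,6R,10S)-4-hydroperoxy-2,4,6,10-tetramethyl-14-phenyltetradecanal | C[C@@H](CCCCc1ccccc1)CCC[C@@H](C)C[C@@](C)(OO)C[C@H](C)C=O | intermediate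
19 | (4S,6R)-4,6-dimethyl-6-[(2R,6S)-2,6-dimethyl-10-phenyldecyl]-1,2-dioxan-3-ol (both anomers) | C[C@@H](CCCCc1ccccc1)CCC[C@@H](C)C[C@]1(C)C[C@H](C)C(O)OO1 | intermediate
20 | (4S,6R)-3-methoxy-4,6-dimethyl-6-[(2R,6S)-2,6-dimethyl-10-phenyldecyl]-1,2-dioxane (both anomers) | C[C@@H](CCCCc1ccccc1)CCC[C@@H](C)C[C@]1(C)C[C@H](C)C(OC)OO1 | intermediate
21 | tert-butyl[(1-methoxyethenyl)oxy]dimethylsilane | C=C(OC)O[Si](C)(C)C(C)(C)C | starting material
22 | (4S,6R)-4,6-dimethyl-6-[(2R,6S)-2,6-dimethyl-10-phenyldecyl]-1,2-dioxan-3-ylium trifluoromethanesulfonate | C[C@@H](CCCCc1ccccc1)CCC[C@@H](C)C[C@]1(C)C[C@H](C)C=[O+]O1.[O-]S(=O)(=O)C(F)(F)F | intermediate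
23 | methyl 2-[(3S,4S,6R)-4,6-dimethyl-6-[(2R,6S)-2,6-dimethyl-10-phenyldecyl]-1,2-dioxan-3-yl]acetate | C[C@@H](CCCCc1ccccc1)CCC[C@@H](C)C[C@]1(C)C[C@H](C)[C@H](CC(=O)OC)OO1 | intermediate
24 | lithium 2-[(3S,4S,6R)-4,6-dimethyl-6-[(2R,6S)-2,6-dimethyl-10-phenyldecyl]-1,2-dioxan-3-yl]acetate | C[C@@H](CCCCc1ccccc1)CCC[C@@H](C)C[C@]1(C)C[C@H](C)[C@H](CC(=O)[O-])OO1.[Li+] | intermediate
25 | 2-[(3S,4S,6R)-4,6-dimethyl-6-[(2R,6S)-2,6-dimethyl-10-phenyldecyl]-1,2-dioxan-3-yl]acetic acid | C[C@@H](CCCCc1ccccc1)CCC[C@@H](C)C[C@]1(C)C[C@H](C)[C@H](CC(=O)O)OO1 | target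

**Step count and risks**

Total steps: 11. Longest linear sequence: 8 steps (1–3, then 7–11); the branch 4–6 joins at step 7 and is equally long.

Steps most likely to fail:

1. Step 8 (the new method). Oxygen may capture the enamine radical cation before the alkene does, so that propanal is α-oxygenated and 15 is left unchanged. Peroxyl radicals may start chain autoxidation of the aldehyde or degrade the amine. The manganese couple may fail to turn over. The C6 epimers may prove hard to separate later.
   Fallback with known chemistry, from 15 to 20: ozonolysis of 15 (O3, CH2Cl2, −78 °C; Me2S) should give (4R,8S)-4,8-dimethyl-12-phenyldodecan-2-one F1. Deprotonation at its methyl group (LDA, THF, −78 °C) and trapping with PhNTf2 should give (4R,8S)-4,8-dimethyl-12-phenyldodec-1-en-2-yl trifluoromethanesulfonate F2. Negishi coupling of F2 (Pd(PPh3)4, THF/DMF, rt) with [(2R)-3-methoxy-2-methyl-3-oxopropyl]zinc bromide F3, prepared from commercial methyl (R)-3-bromo-2-methylpropanoate and activated zinc in DMF, should give methyl (2S,6R,10S)-2,6,10-trimethyl-4-methylidene-14-phenyltetradecanoate F4, so that ring C4 now comes from the chiral pool. DIBAL-H (CH2Cl2, −78 °C) should give (2S,6R,10S)-2,6,10-trimethyl-4-methylidene-14-phenyltetradecanal F5, and PPTS with HC(OMe)3 in MeOH its acetal (2S,6R,10S)-1,1-dimethoxy-2,6,10-trimethyl-4-methylidene-14-phenyltetradecane F6. Mukaiyama–Isayama hydroperoxysilylation (Co(thd)2 cat., O2, Et3SiH, 1,2-dichloroethane, rt) should place the silylperoxy group on the tertiary carbon and give triethyl{[(2S,6R,10S)-1,1-dimethoxy-2,4,6,10-tetramethyl-14-phenyltetradecan-4-yl]peroxy}silane F7 as both epimers at the peroxide carbon (ring C6). TsOH in MeOH should then remove the silyl group and close the ring to 20, accompanied by its 6S epimer as in the main route.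

2. Step 10. The ketene silyl acetal reacts with the ring cation at a rate near the diffusion limit, so facial selectivity at C3 may be poor. The Lewis acid may also trigger heterolysis at the tertiary C6–O bond.
   Fallback, from 20 to 25: allyltrimethylsilane with SnCl4 (CH2Cl2, −78 °C), a slower π-nucleophile for which axial attack on six-membered ring cations is most reliable, should give (3S,4S,6R)-4,6-dimethyl-6-[(2R,6S)-2,6-dimethyl-10-phenyldecyl]-3-(prop-2-en-1-yl)-1,2-dioxane F8, from which the 6S epimer would be removed by HPLC. Ozonolysis of the terminal alkene (O3, CH2Cl2, −78 °C; Me2S) should give 2-[(3S,4S,6R)-4,6-dimethyl-6-[(2R,6S)-2,6-dimethyl-10-phenyldecyl]-1,2-dioxan-3-yl]acetaldehyde F9. Pinnick oxidation (NaClO2, NaH2PO4, 2-methyl-2-butene, t-BuOH/H2O) would then give 25 directly.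

3. Step 11. Hydroxide may open the β-peroxy ester by E1cB elimination, or deprotonate C3–H and fragment the peroxide (Kornblum–DeLaMare), in competition with saponification.
   Fallback, from 20 to 25, avoiding any basic step: treatment of 20 with the known reagent 1,1-bis(trimethylsilyloxy)ethene and TMSOTf (cat., CH2Cl2, −78 °C) should give trimethylsilyl 2-[(3S,4S,6R)-4,6-dimethyl-6-[(2R,6S)-2,6-dimethyl-10-phenyldecyl]-1,2-dioxan-3-yl]acetate F10. This hydrolyses on mildly acidic aqueous work-up to 25; the 6S acid would then be removed by reversed-phase HPLC.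

Further compounds
F1 | step 8 | (4R,8S)-4,8-dimethyl-12-phenyldodecan-2-one | C[C@@H](CCCCc1ccccc1)CCC[C@@H](C)CC(C)=O
F2 | step 8 | (4R,8S)-4,8-dimethyl-12-phenyldodec-1-en-2-yl trifluoromethanesulfonate | C[C@@H](CCCCc1ccccc1)CCC[C@@H](C)CC(=C)OS(=O)(=O)C(F)(F)F
F3 | step 8 | [(2R)-3-methoxy-2-methyl-3-oxopropyl]zinc bromide | Br[Zn]C[C@H](C)C(=O)OC
F4 | step 8 | methyl (2S,6R,10S)-2,6,10-trimethyl-4-methylidene-14-phenyltetradecanoate | C[C@@H](CCCCc1ccccc1)CCC[C@@H](C)CC(=C)C[C@H](C)C(=O)OC
F5 | step 8 | (2S,6R,10S)-2,6,10-trimethyl-4-methylidene-14-phenyltetradecanal | C[C@@H](CCCCc1ccccc1)CCC[C@@H](C)CC(=C)C[C@H](C)C=O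
F6 | step 8 | (2S,6R,10S)-1,1-dimethoxy-2,6,10-trimethyl-4-methylidene-14-phenyltetradecane | C[C@@H](CCCCc1ccccc1)CCC[C@@H](C)CC(=C)C[C@H](C)C(OC)OC
F7 | step 8 | triethyl{[(2S,6R,10S)-1,1-dimethoxy-2,4,6,10-tetramethyl-14-phenyltetradecan-4-yl]peroxy}silane | C[C@@H](CCCCc1ccccc1)CCC[C@@H](C)CC(C)(OO[Si](CC)(CC)CC)C[C@H](C)C(OC)OC
F8 | step 10 | (3S,4S,6R)-4,6-dimethyl-6-[(2R,6S)-2,6-dimethyl-10-phenyldecyl]-3-(prop-2-en-1-yl)-1,2-dioxane | C[C@@H](CCCCc1ccccc1)CCC[C@@H](C)C[C@]1(C)C[C@H](C)[C@H](CC=C)OO1
F9 | step 10 | 2-[(3S,4S,6R)-4,6-dimethyl-6-[(2R,6S)-2,6-dimethyl-10-phenyldecyl]-1,2-dioxan-3-yl]acetaldehyde | C[C@@H](CCCCc1ccccc1)CCC[C@@H](C)C[C@]1(C)C[C@H](C)[C@H](CC=O)OO1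
F10 | step 11 | trimethylsilyl 2-[(3S,4S,6R)-4,6-dimethyl-6-[(2R,6S)-2,6-dimethyl-10-phenyldecyl]-1,2-dioxan-3-yl]acetate | C[C@@H](CCCCc1ccccc1)CCC[C@@H](C)C[C@]1(C)C[C@H](C)[C@H](CC(=O)O[Si](C)(C)C)OO1
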